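Bongardol is cut at both bonds of its ester carbonyl carbon C1: C1–C2 towards the chain and C1–O towards the arylethanol unit. Since C1 caps a strictly linear, unfunctionalised heptacosyl chain (C2–C28), carbon monoxide can supply it. A palladium hydride migrates from an internal double bond to the chain end, takes up CO there, and the primary alcohol cleaves the resulting acyl. One operation thus unites three components, makes two bonds and closes no ring. The para-disubstituted benzene ring is a spectator, its phenol masked as a benzyl ether. The precursor is (Z)-heptacos-13-ene, a plain C27 hydrocarbon assembled by one Wittig coupling. Hydrogenolysis of the benzyl ether ends the route.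

Key step: step 3

Remark: C1 is the ester carbonyl carbon and C2–C28 the chain of the acid part. dtbpx stands for 1,2-bis(di-tert-butylphosphinomethyl)benzene. The target has no stereocentre, and the Z geometry of the heptacosene is lost by design in the carbonylation.

Step 1
Reactants: 1 1-bromotridecane
Product: 2 tridecyl(triphenyl)phosphonium bromide
Conditions: PPh3 (1.05 equiv), MeCN, reflux; trituration with Et2O
Reagents that add atoms: triphenylphosphine, c1ccc(cc1)P(c1ccccc1)c1ccccc1
Why: SN2 quaternisation of the soft nucleophile PPh3 by an unhindered primary alkyl bromide (phosphonium salt formation) is reliable, meets no competing functional group and creates no stereocentre.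

Step 2
Reactants: 2 tridecyl(triphenyl)phosphonium bromide, 3 tetradecanal
Product: 6 (Z)-heptacos-13-ene, via ylide tridecylidene(triphenyl)phosphorane 4 (not isolated), via cis-oxaphosphetane 5 (not isolated)
Conditions: NaN(SiMe3)2 (1.0 equiv), THF, 0 °C, 1 h; then 3, −78 °C to rt; hexane trituration, SiO2 plug
Reagents that add atoms: none
Why: Wittig olefination, in which the lithium-free non-stabilised ylide 4 adds to the aldehyde under kinetic control to give racemic cis-oxaphosphetane 5 (its two transient stereocentres are set by the puckered early transition state that keeps both alkyl chains away from the P-phenyl groups), and stereospecific syn-cycloreversion should give the Z-alkene, whose geometry is not critical for step 3.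

Step 3
Reactants: 6 (Z)-heptacos-13-ene, 7 carbon monoxide, 8 2-[4-(benzyloxy)phenyl]ethanol
Product: 11 2-[4-(benzyloxy)phenyl]ethyl octacosanoate, via alkyl complex [Pd(dtbpx)(n-C27H55)]+ 9 (not isolated), via acyl complex [Pd(dtbpx)(CO-n-C27H55)]+ 10 (not isolated)
Conditions: Pd(OAc)2 (2 mol%), 1,2-bis(di-tert-butylphosphinomethyl)benzene (10 mol%), CH3SO3H (20 mol%), 7 (30 bar), 8 (2 equiv), dry toluene, 100 °C, autoclave
Reagents that add atoms: none
Why: CH3SO3H turns Pd(OAc)2 and dtbpx into the hydride [Pd(dtbpx)H]+ (divalent palladium), which hydropalladates C13=C14 of 6, and fast reversible β-H elimination/re-addition sequences then shift the metal carbon by carbon to the chain end to give the primary alkyl 9. Migratory insertion of 7 into 9 makes the C1–C2 bond (acyl 10), and attack of the CH2OH group of 8 on 10 makes the C1–O bond, releases 11 and regenerates the hydride. The closest known reaction type is the isomerising alkoxycarbonylation of internal fatty alkenes to linear esters with this same catalyst system, applied here in toluene with a twofold amount of a functionalised primary alcohol rather than in neat methanol. The selectivity at stake is regiochemical, terminal against internal carbonyl: the four tert-butyl groups crowd palladium so much that secondary acyls lose CO and walk on faster than 8 can cleave them, while the slim linear acyl is cleaved readily. The substrate supports this because its chain is unbranched and free of heteroatoms, so nothing arrests the migration, both termini lead to the same n-heptacosyl group, and O-benzylation leaves the alcohol of 8 as the sole nucleophile. No ring is closed and no stereocentre is formed, and the alkene geometry set in step 2 is erased.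

Step 4
Reactants: 11 2-[4-(benzyloxy)phenyl]ethyl octacosanoate
Product: 12 bongardol [2-(4-hydroxyphenyl)ethyl octacosanoate]
Conditions: H2 (1 atm), 10% Pd/C, EtOAc, 45 °C
Reagents that add atoms: none
Why: Catalytic hydrogenolysis should cleave only the benzylic C–O bond of the aryl benzyl ether, because the ester oxygen sits on a homobenzylic CH2 and the saturated chain offers nothing to reduce, while gentle warming keeps the waxy substrate in solution.

Compound list
1 | 1-bromotridecane (C13H27Br) | CCCCCCCCCCCCCBr | starting material
2 | tridecyl(triphenyl)phosphonium bromide | CCCCCCCCCCCCC[P+](c1ccccc1)(c1ccccc1)c1ccccc1.[Br-] | intermediate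
3 | tetradecanal (C14H28O) | CCCCCCCCCCCCCC=O | starting material
4 | tridecylidene(triphenyl)phosphorane (ylide, not isolated) | CCCCCCCCCCCCC=P(c1ccccc1)(c1ccccc1)c1ccccc1 | intermediate
5 | rac-cis-3-dodecyl-2,2,2-triphenyl-4-tridecyl-1,2λ5-oxaphosphetane (one enantiomer drawn, not isolated) | CCCCCCCCCCCC[C@@H]1[C@H](CCCCCCCCCCCCC)OP1(c1ccccc1)(c1ccccc1)c1ccccc1 | intermediate
6 | (Z)-heptacos-13-ene (C27H54) | CCCCCCCCCCCC/C=C\CCCCCCCCCCCCC | intermediate
7 | carbon monoxide | [C-]#[O+] | starting material
8 | 2-[4-(benzyloxy)phenyl]ethanol | OCCc1ccc(OCc2ccccc2)cc1 | starting material
9 | [Pd(dtbpx)(n-C27H55)](O3SCH3), n-heptacosyl complex of divalent palladium, agostic or solvent-stabilised (not isolated) | CCCCCCCCCCCCCCCCCCCCCCCCCCC[Pd-]1[P+](C(C)(C)C)(C(C)(C)C)Cc2ccccc2C[P+]1(C(C)(C)C)C(C)(C)C.CS(=O)(=O)[O-] | intermediate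
10 | [Pd(dtbpx)(CO-n-C27H55)](O3SCH3), octacosanoyl complex of divalent palladium (not isolated) | CCCCCCCCCCCCCCCCCCCCCCCCCCCC(=O)[Pd-]1[P+](C(C)(C)C)(C(C)(C)C)Cc2ccccc2C[P+]1(C(C)(C)C)C(C)(C)C.CS(=O)(=O)[O-] | intermediate
11 | 2-[4-(benzyloxy)phenyl]ethyl octacosanoate (C43H70O3) | CCCCCCCCCCCCCCCCCCCCCCCCCCCC(=O)OCCc1ccc(OCc2ccccc2)cc1 | intermediate
12 | bongardol, 2-(4-hydroxyphenyl)ethyl octacosanoate (C36H64O3) | CCCCCCCCCCCCCCCCCCCCCCCCCCCC(=O)OCCc1ccc(O)cc1 | target

Total step count: 4
Longest linear sequence: 4 steps (1 → 2 → 6 → 11 → 12)

Steps most likely to fail

**Step 3.**
- What may go wrong: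
  - At the modest alcohol concentration possible in toluene, cleavage of the acyl may become too slow. The catalyst would then decay to zerovalent palladium (palladium black) and only isomerised alkene would remain.
  - Acid-promoted loss or migration of the benzyl group, self-etherification of the alcohol, or capture of the acyl by traces of water could add to the loss. Most of the acid should, however, be held as the phosphonium salt of the surplus ligand.
- The fallback sets out from 6 and comes back at 11. It separates the C–C bond formation from the attachment of the arylethanol.
  - Compound 6 is carbonylated with the same catalyst in methanol/toluene, that is, with the alcohol in large excess as in the standard form of the reaction. This should give methyl octacosanoate F1.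
  - The C1–O bond to the linker is then made by classical acyl substitution. Transesterification of F1 with 8 (Ti(OiPr)4 cat., toluene, reflux, methanol taken up by 4 Å molecular sieves) should deliver 11.

**Step 2.**
- What may go wrong:
  - The basic ylide or surplus amide may enolise the aldehyde and cause self-aldol condensation.
  - The waxy, hygroscopic salt may be deprotonated incompletely.
  - Phosphorus residues may carry over and compete with dtbpx for palladium in step 3.
- The fallback sets out from 1 and comes back at 6 by a phosphorus-free alkyne route.
  - Commercial tetradec-1-yne is deprotonated (n-BuLi, THF, −78 to 0 °C) to lithium tetradec-1-yn-1-ide F2.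
  - F2 is alkylated with 1 (DMPU co-solvent, rt to 50 °C) to give heptacos-13-yne F3.
  - cis-Selective semihydrogenation of F3 (H2, Pd/CaCO3 poisoned with Pb(OAc)2, quinoline, hexane) should give 6. Any over-reduced alkane would only be an inert diluent in step 3.

**Step 4.**
- What may go wrong: the heterogeneous hydrogenolysis may stall, either because the waxy substrate crystallises onto the catalyst or because phosphine traces carried over from step 3 poison it.
- The fallback sets out from 11 and comes back at 12. It replaces reductive cleavage by homogeneous acidolysis in the presence of a cation scavenger.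
  - The conditions are CF3CO2H and pentamethylbenzene in CH2Cl2 at rt to 35 °C, as established for O-benzyl tyrosine units in peptide chemistry.
  - The benzyl cation is captured by the scavenger, the primary alkyl ester should not be touched, and no new compound lies on this way.

Further compounds
F1 | step 3 | methyl octacosanoate | CCCCCCCCCCCCCCCCCCCCCCCCCCCC(=O)OC
F2 | step 2 | lithium tetradec-1-yn-1-ide | [Li]C#CCCCCCCCCCCCCC
F3 | step 2 | heptacos-13-yne | CCCCCCCCCCCCC#CCCCCCCCCCCCCC
F0 | step 4 | none | none
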